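**Strategy.** The cyclohexane C2–C3–C4–C5–C9–C10 (chain numbering: lactone carbonyl C1, pyran oxygen on C2 and C13, heptyl C16–C22) is not closed directly. It is grown from the cyclopentane C3–C4–C5–C9–C10 of a cis-diquinane by an α-ketol (acyloin) rearrangement. The disconnection rests on the C2 tertiary carbinol flanked by the C1 lactone carbonyl and the oxygenated C3. A C3-hydroxy α-keto-δ-lactone tied to O5 (bicyclo[3.2.1]) shifts C10 from C3 to C2. One operation gives the cyclohexanone, the bicyclo[2.2.2] lactone and the C2 quaternary centre. All stereocentres are relayed from C9, set by asymmetric deprotonation of a meso ketone.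

Key step: step 11

Numbering used below: C1 lactone C=O; C2 quaternary C–O; C3 CHOH; C4 CH2; C5 quaternary C–O (lactone); C6 CH2; C7 CHOH; C8 CH2; C9 and C10 ring-fusion CH; C11=C12(CH3); C13 OCH; C14=C15; C16–C22 heptyl. SMILES leave C11 (compounds 8–15) and C2 (compound 13) unspecified because both epimers are carried.

Assumption: the sense of induction of the chiral lithium amide in step 2 is taken as stated; if it proves opposite, the equally available (R,R)-amide is used.

**Step 1**
Reactants: 1 cis-bicyclo[3.3.0]octane-3,7-dione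
Product: 2 cis-7,7-(ethylenedioxy)bicyclo[3.3.0]octan-3-one
Conditions: ethylene glycol (1.0 equiv), TsOH·H2O (cat.), toluene, reflux, Dean–Stark
Reagents that add atoms: ethylene glycol, OCCO
Why: Acid-catalysed mono-ketalisation of the meso diketone with one equivalent of diol should give the Cs-symmetric mono-ketal, with no stereocentre created.

**Step 2**
Reactants: 2 mono-ketal
Product: 3 (1R,5S)-7,7-(ethylenedioxy)-3-(trimethylsilyloxy)bicyclo[3.3.0]oct-2-ene
Conditions: lithium (S,S)-bis(1-phenylethyl)amide (from the amine and n-BuLi), LiCl, TMSCl (in situ quench), THF, −100 °C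
Reagents that add atoms: chlorotrimethylsilane, C[Si](C)(C)Cl
Why: Asymmetric deprotonation of the meso ketone by a chiral lithium amide with internal silyl quench should select one of the two enantiotopic α-methylenes and thereby fix the absolute configuration of the future C9.

**Step 3**
Reactants: 3 enol silane
Product: 4 (5S)-7,7-(ethylenedioxy)bicyclo[3.3.0]oct-1-en-3-one
Conditions: Pd(OAc)2 (10 mol %), O2 (1 atm), DMSO, 25 °C
Reagents that add atoms: none
Why: Saegusa–Ito oxidation (palladium enolate, β-hydride elimination of the ring-fusion hydrogen) should give the bicyclic enone and leave C9 as the only stereocentre.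

**Step 4**
Reactants: 4 enone
Product: 5 epoxy ketone (4,5-epoxide cis to 9-H)
Conditions: H2O2 (30 % aq.), NaOH (cat.), MeOH, 0 °C
Reagents that add atoms: hydrogen peroxide, OO
Why: Weitz–Scheffer nucleophilic epoxidation can deliver oxygen to the ring-fusion carbon only on the face of 9-H, because only a cis-fused diquinane can form, which sets the C5–O centre.

**Step 5**
Reactants: 6 (E)-dec-2-enal
Product: 7 (2E,4E)-2-methyldodeca-2,4-dienal
Conditions: Ph3P=C(CH3)CHO, toluene, 90 °C
Reagents that add atoms: 2-(triphenylphosphoranylidene)propanal, CC(C=O)=P(c1ccccc1)(c1ccccc1)c1ccccc1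
Why: Wittig olefination with the formyl-stabilised ylide should give the (2E)-trisubstituted enal and leave the existing (E)-alkene untouched.

**Step 6**
Reactants: 5 epoxy ketone; 7 dienal
Product: 9 C11 silyl ether of the C10 aldol adduct, via aldol adduct 8 (not isolated)
Conditions: LiN(i-Pr)2 (LDA), THF, −78 °C; 7; then TBSOTf, −78 °C
Reagents that add atoms: tert-butyldimethylsilyl triflate, CC(C)(C)[Si](C)(C)OS(=O)(=O)C(F)(F)F
Why: Kinetic lithium enolate aldol addition at the only enolisable α-carbon (C10), with the aldehyde approaching the convex face anti to the C9–C8 bond so that the chain is cis to 9-H, followed by silylation of the aldolate; the C11 centre is destroyed in step 12.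

**Step 7**
Reactants: 9 epoxy ketone silyl ether
Product: 10 β-hydroxy ketone (5-OH cis to 9-H)
Conditions: SmI2 (2.2 equiv), THF/MeOH, −90 °C
Reagents that add atoms: none
Why: Reductive opening of the α,β-epoxy ketone by SmI2 (cleavage of the Cα–O bond of the ketyl) should give the β-hydroxy ketone with the C5 configuration retained.

**Step 8**
Reactants: 10 β-hydroxy ketone
Product: 11 5-O-bromoacetate
Conditions: BrCH2COBr, pyridine, CH2Cl2, −20 → 0 °C
Reagents that add atoms: bromoacetyl bromide, O=C(Br)CBr
Why: O-Acylation of the tertiary alcohol under weakly basic conditions should install C1 and C2 without β-elimination of the new ester.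

**Step 9**
Reactants: 11 bromoacetate
Product: 12 bridged δ-lactone (3-OH, C2H2)
Conditions: SmI2 (2.2 equiv), THF, −78 °C
Reagents that add atoms: none
Why: In this SmI2-promoted intramolecular Reformatsky reaction the samarium enolate is tethered to O5 and can reach the C3 ketone only from the O5 face, so C2 is attached cis to O5 and the new 3-OH is trans.

**Step 10**
Reactants: 12 bridged lactone
Product: 13 2-hydroxy lactone (C2 epimers)
Conditions: LiN(i-Pr)2 (2.5 equiv), THF, −78 °C; 3-phenyl-2-(phenylsulfonyl)oxaziridine, −78 °C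
Reagents that add atoms: 3-phenyl-2-(phenylsulfonyl)oxaziridine, O=S(=O)(c1ccccc1)N1OC1c1ccccc1
Why: Davis enolate hydroxylation of the alkoxide–enolate dianion should oxygenate C2; its configuration does not matter because C2 becomes a ketone in step 11.

**Step 11**
Reactants: 13 2-hydroxy lactone
Product: 15 ring-expanded 2-hydroxy-3-oxo lactone (2-oxabicyclo[2.2.2]octan-3-one core), via α-keto lactone 14 (not isolated)
Conditions: (COCl)2, DMSO, CH2Cl2, −78 °C; Et3N, −78 → 0 °C
Reagents that add atoms: none
Why: Swern oxidation of the C2 carbinol gives the α-keto-δ-lactone 14, and the triethylamine present then lets the C3 oxygen push the C3–C10 bond onto the adjacent C2 ketone (α-ketol or acyloin rearrangement; closest precedents are the bicyclo[3.2.1]octane to bicyclo[2.2.2]octane ketol shift of bridged α-hydroxy ketones and the rearrangement of β-hydroxy-α-keto esters to α-hydroxy-β-keto esters). No ring is closed by cyclisation: the cyclopentane C3–C4–C5–C9–C10 is enlarged by one atom to the cyclohexane C2–C3–C4–C5–C9–C10 by a suprafacial 1,2-shift, and the six-membered lactone of the bicyclo[3.2.1] frame thereby becomes the lactone bridge of the 2-oxabicyclo[2.2.2]octane. C10 migrates with retention, and the new C2 centre can form in one configuration only because C1 stays tied to O5, so the C2 hydroxyl is placed anti to the lactone bridge without external control. The selectivity needed is migration of C10 rather than C4: in the chair-like lactone ring of 14 the C3–C10 bond is axial and parallel to the π* orbital of the C2 carbonyl while C3–C4 lies near its nodal plane, and C10 is also the more substituted carbon. The shift should be driven by exchange of the vicinal dicarbonyl for an isolated ketone and an ester, and it is stopped at 15 (weak base, 0 °C) before a second shift of the C1 acyl carbon can set in.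

**Step 12**
Reactants: 15 ring-expanded ketol
Product: 17 pyran 3,7-diketone, via pyran ketal 16 (not isolated)
Conditions: Bi(OTf)3 (5 mol %), CH2Cl2, −20 °C; then THF/H2O (4:1), 23 °C
Reagents that add atoms: water, O
Why: Bi(OTf)3 ionises the dienylic silyl ether to a pentadienyl cation that the C2 hydroxyl captures at C13 in a six-ring-forming intramolecular allylic etherification (SN1′ type), where O2 can reach C13 only from the face anti to 10-H and the nonenyl group sits in the outward position of the (12E)-derived cation so that 13-H ends cis to 10-H, and the same catalyst in wet THF then hydrolyses the dioxolane.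

**Step 13**
Reactants: 17 pyran diketone
Product: 18 target
Conditions: LiBH(s-Bu)3 (2.5 equiv), THF, −78 °C; pH 7 buffer
Reagents that add atoms: none
Why: Ketone reduction by a bulky trialkylborohydride under steric approach control should deliver hydride to C7 from the convex face of the cis-fused cyclopentanone (the face of O5 and 9-H) and to C3 from the side of the flat lactone bridge away from 10-H, giving 7-OH cis to C4 and C10 and 3-OH syn to the C9–C10 bridge.

**Compound list**

1 | cis-bicyclo[3.3.0]octane-3,7-dione (meso) | O=C1C[C@@H]2CC(=O)C[C@@H]2C1 | starting material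
2 | cis-7,7-(ethylenedioxy)bicyclo[3.3.0]octan-3-one (meso mono-ketal) | O=C1C[C@@H]2CC3(OCCO3)C[C@@H]2C1 | intermediate
3 | (1R,5S)-7,7-(ethylenedioxy)-3-(trimethylsilyloxy)bicyclo[3.3.0]oct-2-ene | C[Si](C)(C)OC1=C[C@@H]2CC3(OCCO3)C[C@@H]2C1 | intermediate
4 | (5S)-7,7-(ethylenedioxy)bicyclo[3.3.0]oct-1-en-3-one | O=C1C=C2CC3(OCCO3)C[C@@H]2C1 | intermediate
5 | epoxy ketone: C3 ketone, 4,5-epoxide cis to 9-H, C7 dioxolane | O=C1[C@H]2O[C@]23CC4(OCCO4)C[C@@H]3C1 | intermediate
6 | (E)-dec-2-enal | CCCCCCC/C=C/C=O | starting material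
7 | (2E,4E)-2-methyldodeca-2,4-dienal | CCCCCCC/C=C/C=C(\C)C=O | intermediate
8 | aldol adduct: 5 carrying a (2E,4E)-1-hydroxy-2-methyldodeca-2,4-dienyl group at C10, cis to 9-H (C11 epimers; not isolated) | O=C1[C@H]2O[C@]23CC4(OCCO4)C[C@@H]3[C@H]1C(O)/C(C)=C/C=C/CCCCCCC | intermediate
9 | 11-O-tert-butyldimethylsilyl ether of 8 | O=C1[C@H]2O[C@]23CC4(OCCO4)C[C@@H]3[C@H]1C(O[Si](C)(C)C(C)(C)C)/C(C)=C/C=C/CCCCCCC | intermediate
10 | β-hydroxy ketone: C3-oxo cis-diquinane, 5-OH cis to 9-H, C7 dioxolane, 11-OTBS dienyl chain at C10 | O=C1C[C@]2(O)CC3(OCCO3)C[C@@H]2[C@H]1C(O[Si](C)(C)C(C)(C)C)/C(C)=C/C=C/CCCCCCC | intermediate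
11 | 5-O-bromoacetate of 10 | O=C1C[C@]2(OC(=O)CBr)CC3(OCCO3)C[C@@H]2[C@H]1C(O[Si](C)(C)C(C)(C)C)/C(C)=C/C=C/CCCCCCC | intermediate
12 | bridged δ-lactone (2-oxabicyclo[3.2.1]octan-3-one core; C1 carbonyl, C2H2, 3-OH trans to the lactone bridge) | O[C@@]12CC(=O)O[C@]3(CC4(OCCO4)C[C@@H]3[C@H]1C(O[Si](C)(C)C(C)(C)C)/C(C)=C/C=C/CCCCCCC)C2 | intermediate
13 | 2-hydroxy derivative of 12 (C2 epimers) | O[C@@]12C(O)C(=O)O[C@]3(CC4(OCCO4)C[C@@H]3[C@H]1C(O[Si](C)(C)C(C)(C)C)/C(C)=C/C=C/CCCCCCC)C2 | intermediate
14 | 2-oxo derivative of 12: 3-hydroxy α-keto-δ-lactone (not isolated) | O[C@@]12C(=O)C(=O)O[C@]3(CC4(OCCO4)C[C@@H]3[C@H]1C(O[Si](C)(C)C(C)(C)C)/C(C)=C/C=C/CCCCCCC)C2 | intermediate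
15 | ring-expanded ketol: cyclohexan-3-one C2–C3–C4–C5–C9–C10 bridged by the C1–O5 lactone (2-oxabicyclo[2.2.2]octan-3-one), 2-OH, C7 dioxolane, 11-OTBS dienyl chain at C10 | O[C@@]12C(=O)O[C@]3(CC4(OCCO4)C[C@@H]3[C@H]1C(O[Si](C)(C)C(C)(C)C)/C(C)=C/C=C/CCCCCCC)CC2=O | intermediate
16 | pyran ketal: 2,13-ether closed, C3 ketone, C7 dioxolane (not isolated) | CCCCCCC/C=C/[C@H]1O[C@@]23C(=O)O[C@]4(CC5(OCCO5)C[C@@H]4[C@H]2C=C1C)CC3=O | intermediate
17 | 3,7-diketone of the target skeleton | CCCCCCC/C=C/[C@H]1O[C@@]23C(=O)O[C@]4(CC(=O)C[C@@H]4[C@H]2C=C1C)CC3=O | intermediate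
18 | CNP0127096.2, (2S,3R,5R,7R,9R,10R,13R,14E)-2,13-epoxy-3,7-dihydroxy-12-methyl-2,10:5,9-dicyclodocosa-11,14-dien-5-olide | CCCCCCC/C=C/[C@H]1O[C@@]23C(=O)O[C@]4(C[C@H](O)C[C@@H]4[C@H]2C=C1C)C[C@H]3O | target

**Step count.** Total: 13 steps. Longest linear sequence: 12 steps (steps 1–4 and 6–13).

**Steps most likely to fail**

Step 11. The ketol manifold is reversible, so kinetic control may erode: the shift may run backwards, or a second 1,2-shift of the C1 acyl carbon from C2 to C3 may lead on to an isomeric γ-lactone. The fallback replaces it by an irreversible carbenoid ring enlargement, sets out from 10 and returns at 15. Compound 10 is treated with ethyl lithiodiazoacetate (THF, −78 °C) to give the α-diazo-β-hydroxy ester F1; either C3 epimer serves. Rh2(OAc)4 in CH2Cl2 then expels dinitrogen with 1,2-shift of the secondary C10 to the carbenoid carbon, which should give the ring-enlarged β-keto ester F2; the cyclohexanone still arises by one-carbon ring expansion, but the regiochemistry rests on migratory aptitude alone. Hydroxylation of its potassium enolate (KN(SiMe3)2, Davis oxaziridine) anti to the C10 side chain gives the α-hydroxy-β-keto ester F3. Ti(OEt)4-mediated lactonisation onto the C5 hydroxyl returns to 15.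

Step 12. The pentadienyl cation may be captured by water or at C15, a prematurely liberated C11 hydroxyl may translactonise onto C1, and C13 may slowly epimerise during the acidic ketal hydrolysis. The fallback closes the ring under neutral conditions, sets out from 15 and returns at 16. Compound 15 is desilylated with buffered HF·pyridine to the allylic alcohol F4 and converted with methyl chloroformate and pyridine into the methyl carbonate F5. Pd(PPh3)4 in THF then effects a zerovalent-palladium-catalysed intramolecular allylic etherification through the π-allyl complex, O2 attacking C13 anti to the metal, to give the pyran ketal 16. This is hydrolysed as in step 12.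

Step 13. Facial selectivity at C3 may be poor (hydride delivery from the C9–C10 side), and the lactone may be attacked. The fallback reduces the two ketones separately with catalyst control at C3, sets out from 17 and returns at 18. NaBH4 (MeOH/CH2Cl2, −78 °C) should reduce only the unhindered cyclopentanone from its convex face to give the 7-hydroxy-3-ketone F6. The C3 ketone is then reduced with catecholborane and the (S)-Me-CBS oxazaborolidine, (S)-1-methyl-3,3-diphenyltetrahydro-1H,3H-pyrrolo[1,2-c][1,3,2]oxazaborole, with C2 as the large group, to give 18.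

**Further compounds**

F1 | step 11 | ethyl 2-diazo-2-(3-hydroxy cis-diquinan-3-yl)acetate derived from 10 (C3 epimers, 5-OH free) | CCOC(=O)C(=[N+]=[N-])C1(O)C[C@]2(O)CC3(OCCO3)C[C@@H]2[C@H]1C(O[Si](C)(C)C(C)(C)C)/C(C)=C/C=C/CCCCCCC
F2 | step 11 | ring-enlarged β-keto ester: ethyl 3-oxocyclohexane-2-carboxylate C2–C3–C4–C5–C9–C10 with 5-OH (C2 epimers) | CCOC(=O)C1C(=O)C[C@]2(O)CC3(OCCO3)C[C@@H]2[C@H]1C(O[Si](C)(C)C(C)(C)C)/C(C)=C/C=C/CCCCCCC
F3 | step 11 | 2-hydroxy derivative of F2, ester cis to 5-OH | CCOC(=O)[C@@]1(O)C(=O)C[C@]2(O)CC3(OCCO3)C[C@@H]2[C@H]1C(O[Si](C)(C)C(C)(C)C)/C(C)=C/C=C/CCCCCCC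
F4 | step 12 | C11 alcohol from 15 (C11 epimers) | O[C@@]12C(=O)O[C@]3(CC4(OCCO4)C[C@@H]3[C@H]1C(O)/C(C)=C/C=C/CCCCCCC)CC2=O
F5 | step 12 | C11 methyl carbonate of F4 | O[C@@]12C(=O)O[C@]3(CC4(OCCO4)C[C@@H]3[C@H]1C(OC(=O)OC)/C(C)=C/C=C/CCCCCCC)CC2=O
F6 | step 13 | 7-hydroxy-3-ketone (3-dehydro target) | CCCCCCC/C=C/[C@H]1O[C@@]23C(=O)O[C@]4(C[C@H](O)C[C@@H]4[C@H]2C=C1C)CC3=O
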